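The route takes ring B (C5–C10, with the C8 methyl) from (R)-carvone. The carvone stereocentre becomes C5, and its isopropenyl group is a latent C4 that already carries C18 and C19. Everything rests on the C3–C4 bond. The key step exploits the quaternary gem-dimethyl C4 next to C5. A hydrogen atom is added to the isopropenyl CH2, and the tertiary C4 radical closes ring A onto a vinyl sulfone, giving the trans-decalin in one operation. Precursor 7 is carvone whose C10 bears a methyl (cis to isopropenyl) and a 2-(phenylsulfonyl)allyl group (trans). The sulfone is kept until the Li/NH3 step, because it cannot be cleaved reductively beside the first enone.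

Key step: step 3

Assumption: bromide 5 is taken as a catalogue compound; labdane numbering is used throughout (carvone C1, C2, C3, C4, C5, C6 = C9, C8, C7, C6, C5, C10); transient centres (C10 in 4, C2 in 8–11, C9 in 10) are drawn as the expected major epimer.

Step 1
Reactants: 1 (R)-(−)-carvone; 2 iodomethane
Product: 4 (5R,6S)-6-methylcarvone, via lithium dienolate 3 (not isolated)
Conditions: LiN(iPr)2, THF, −78 °C; MeI, −78 → 0 °C
Reagents that add atoms: iodomethane (2), CI
Why: Kinetic deprotonation at the α′ carbon (C10) gives the cross-conjugated dienolate, and its SN2 methylation (enolate alkylation) brings in C20; the new centre (mainly methyl trans to isopropenyl) does not matter because step 2 makes it planar again.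

Step 2
Reactants: 4 (5R,6S)-6-methylcarvone; 5 3-bromo-2-(phenylsulfonyl)prop-1-ene
Product: 7 (5S,6S)-6-methyl-6-[2-(phenylsulfonyl)allyl]carvone, via lithium enolate 6 (not isolated)
Conditions: LiN(iPr)2, THF/DMPU, −78 → −10 °C; 5, −78 °C
Reagents that add atoms: 3-bromo-2-(phenylsulfonyl)prop-1-ene (5), C=C(CBr)S(=O)(=O)c1ccccc1
Why: The tetrasubstituted α′ enolate is alkylated (SN2 or SN2′, both giving the same product) on the face opposite the neighbouring isopropenyl group, as is usual for 6-alkylcarvones, so C1 ends up trans to C4 and quaternary C10 is fixed with its methyl β.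

Step 3
Reactants: 7 (5S,6S)-6-methyl-6-[2-(phenylsulfonyl)allyl]carvone
Product: 8 trans-fused 2α-phenylsulfonyl-4,4,8,10β-tetramethyl-7-en-9-one (5α-H)
Conditions: Fe(acac)3 (30 mol %), PhSiH3 (2.5 equiv, slow addition), EtOH/(CH2OH)2 5:1, 0.02 M, 60 °C
Reagents that add atoms: none
Why: PhSiH3 converts Fe(acac)3 in ethanol into an iron hydride that hands a hydrogen atom to the CH2 terminus of the isopropenyl group, which completes the C18/C19 gem-dimethyl pair and leaves a nucleophilic tertiary radical on C4. That radical adds to C3, the unsubstituted end of the vinyl sulfone, and the resulting α-sulfonyl radical on C2 is reduced by divalent iron and protonated by ethanol, which regenerates trivalent iron. The closest known reaction type is the iron-catalysed hydrogen-atom-transfer reductive coupling of unactivated alkenes with vinyl sulfones, acrylates or enones (a Giese addition started from an alkene), which has also been run intramolecularly. Ring A closes in the 6-endo-trig mode, because the 5-exo alternative would force the bulky radical onto the fully substituted, polarity-mismatched C2 and would create an unstabilised primary radical. No ring-fusion centre is made here: C4 on C5 and C1 on C10 are already trans on ring B, so only the trans-decalin is within reach, and the single new centre C2 should settle with the sulfonyl group equatorial (2α) on protonation, a configuration without consequence since C2 becomes CH2 in step 6. The step needs hydrogen-atom transfer to choose the electron-neutral 1,1-disubstituted alkene over the electron-poor C7=C8 enone and C2=C3 vinyl sulfone, which the polarity and substitution of the three alkenes secure, while dilution and slow silane addition keep the C4 radical from being quenched before it cyclises.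

Step 4
Reactants: 8 trans-fused sulfonyl enone; 9 allylmagnesium bromide
Product: 10 9α-allyl-9β-hydroxy-7-ene sulfone
Conditions: CH2=CHCH2MgBr (2.5 equiv), THF, −78 °C; H2O work-up
Reagents that add atoms: allylmagnesium bromide (9), C=CC[Mg]Br
Why: Allyl Grignard reagents add 1,2 to hindered enones (Grignard addition) faster than they deprotonate a sulfone, mainly from the α face opposite the axial 10β-methyl, and either C9 epimer serves because step 5 erases this carbinol centre.

Step 5
Reactants: 10 9α-allyl-9β-hydroxy-7-ene sulfone
Product: 11 9-allyl-8-en-7-one sulfone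
Conditions: pyridinium chlorochromate [C5H5NH][CrO3Cl], 4 Å molecular sieves, CH2Cl2, rt
Reagents that add atoms: pyridinium chlorochromate (delivers the C7 oxygen, the C9 oxygen leaves with chromium), [O-][Cr](=O)(=O)Cl.c1cc[nH+]cc1
Why: In the Babler–Dauben oxidative transposition the tertiary allylic chromate ester shifts [3,3] to C7 and is oxidised there by hexavalent chromium, which moves the carbonyl to C7 and leaves the allyl group on the new C8=C9 bond, while sulfone and terminal alkene are inert.

Step 6
Reactants: 11 9-allyl-8-en-7-one sulfone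
Product: 13 7-trimethylsilyloxy-14,15,16-trinorlabda-7,12-diene, via lithium C7 enolate 12 (not isolated)
Conditions: Li (excess), NH3/THF, t-BuOH (2 equiv), −78 °C; NH3 evaporated; Me3SiCl, Et3N, THF, 0 °C
Reagents that add atoms: chlorotrimethylsilane, C[Si](C)(C)Cl
Why: The dissolving-metal (Birch-type) enone reduction protonates the C9 carbanion axially from the α face, giving 9α-H with the equatorial 9β side chain and a regiodefined C7=C8 enolate that is trapped on oxygen, while the same electrons cleave the C2–S bond (reductive desulfonylation), which could not be done selectively on enone 8.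

Step 7
Reactants: 13 trimethylsilyl enol ether
Product: 15 8α-hydroxy-14,15,16-trinorlabd-12-en-7-one, via 8α-trimethylsilyloxy ketone 14 (not isolated)
Conditions: mCPBA (1.05 equiv), CH2Cl2, −20 °C; then 1 M HCl, THF, rt
Reagents that add atoms: mCPBA, O=C(OO)c1cccc(Cl)c1
Why: In this Rubottom oxidation the electron-rich enol ether is epoxidised far faster than the monosubstituted alkene and from the α face, because the axial 10β-methyl covers the β face of C8, so the hydroxyl is 8α and the methyl becomes 8β.

Step 8
Reactants: 15 8α-hydroxy 7-ketone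
Product: 16 7,8α-bis(triethylsilyloxy)-14,15,16-trinorlabda-6,12-diene
Conditions: Et3SiOTf (3 equiv), Et3N, CH2Cl2, 0 °C → rt
Reagents that add atoms: triethylsilyl triflate, CC[Si](CC)(CC)OS(=O)(=O)C(F)(F)F
Why: Under soft enolisation with a silyl triflate and an amine the ketone can enolise only towards C6 because C8 is quaternary, and the tertiary alcohol is silylated in the same operation, so it is protected at no cost in steps.

Step 9
Reactants: 16 bis(triethylsilyl) enol ether
Product: 17 6α,8α-bis(triethylsilyloxy)-14,15,16-trinorlabd-12-en-7-one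
Conditions: mCPBA (1.05 equiv), hexane/CH2Cl2, −15 → 0 °C
Reagents that add atoms: mCPBA, O=C(OO)c1cccc(Cl)c1
Why: In this second Rubottom oxidation attack on the α face (the β face of C6 is closed by the syn-axial 10β- and 4β-methyls) and a 1,4-silyl shift give the equatorial 6α-silyloxy ketone, a provisional centre that puts oxygen on C6 and keeps O6 distinguishable from O7.

Step 10
Reactants: 17 6α,8α-bis(triethylsilyloxy) 7-ketone
Product: 18 6α,8α-bis(triethylsilyloxy)-14,15,16-trinorlabd-12-en-7β-ol
Conditions: LiAlH4, Et2O, −40 → 0 °C
Reagents that add atoms: none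
Why: In this hydride reduction of a cyclohexanone the small hydride attacks C7 axially from the α face, anti to the adjacent axial 8β-methyl, and gives the equatorial 7β-alcohol, while the cold aluminium alkoxide does not promote silyl migration.

Step 11
Reactants: 18 7β-alcohol; 19 acetic anhydride
Product: 20 7β-acetoxy-6α,8α-bis(triethylsilyloxy)-14,15,16-trinorlabd-12-ene
Conditions: Ac2O, DMAP, pyridine, 40 °C
Reagents that add atoms: acetic anhydride (19), CC(=O)OC(C)=O
Why: DMAP-catalysed acylation of the only free hydroxyl puts the acetate of the target on O7, where it also protects this oxygen for the rest of the route.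

Step 12
Reactants: 20 7β-acetate; 21 methacrolein
Product: 22 (12E)-7β-acetoxy-6α,8α-bis(triethylsilyloxy)-15-norlabd-12-en-14-al
Conditions: methacrolein (10 equiv), second-generation Grubbs catalyst RuCl2(=CHPh)(PCy3)(SIMes) (5 mol %), CH2Cl2, 40 °C
Reagents that add atoms: methacrolein (21), C=C(C)C=O
Why: Olefin cross-metathesis of an unhindered terminal alkene with excess methacrolein is an established route to 2-methyl-2-enals and sets C12=C13 as the thermodynamically preferred E isomer.

Step 13
Reactants: 22 (12E)-enal; 23 methyltriphenylphosphonium bromide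
Product: 25 (12E)-7β-acetoxy-6α,8α-bis(triethylsilyloxy)labda-12,14-diene, via methylenetriphenylphosphorane 24 (not isolated)
Conditions: Ph3PCH3Br (1.5 equiv), KN(SiMe3)2 (1.4 equiv), THF, 0 °C; then 22, −78 → 0 °C
Reagents that add atoms: methyltriphenylphosphonium bromide (23), C[P+](c1ccccc1)(c1ccccc1)c1ccccc1.[Br-]
Why: Wittig methylenation of the aldehyde, which is far more electrophilic than the shielded acetate in a substrate without free hydroxyls, adds C15 and completes the diene without touching the E double bond.

Step 14
Reactants: 25 bis(triethylsilyl) diene acetate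
Product: 26 (12E)-7β-acetoxylabda-12,14-diene-6α,8α-diol
Conditions: Et3N·3HF, MeCN/THF, rt
Reagents that add atoms: none
Why: Near-neutral fluoride cleaves both triethylsilyl ethers (fluoride desilylation), the absence of base avoiding acetyl migration and the absence of strong acid avoiding cyclisation of the 8-hydroxyl onto the diene.

Step 15
Reactants: 26 6α,8α-diol 7β-acetate
Product: 27 (12E)-7β-acetoxy-8α-hydroxylabda-12,14-dien-6-one
Conditions: Dess–Martin periodinane, CH2Cl2, 0 °C → rt
Reagents that add atoms: none
Why: Dess–Martin oxidation takes the only secondary alcohol to the C6 ketone under non-basic conditions, so the 5α-H and 7α-H centres beside the carbonyl are not epimerised and the tertiary 8-hydroxyl and the diene are untouched.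

Step 16
Reactants: 27 6-ketone
Product: 28 (12E)-7β-acetoxylabda-12,14-diene-6β,8α-diol (CNP0225877.1)
Conditions: NaBH4, CeCl3·7H2O, MeOH, −40 → −10 °C
Reagents that add atoms: none
Why: In this Luche-type borohydride reduction the β face of C6 is closed by the two syn-axial methyls (C20 and the 4β-methyl), so hydride arrives from the α face and gives the axial 6β-alcohol, while low temperature and low basicity keep the acetate on O7.

Compound list
1 | (R)-(−)-carvone | CC1=CC[C@H](CC1=O)C(C)=C | starting material
2 | iodomethane | CI | starting material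
3 | lithium cross-conjugated dienolate of carvone (OLi on C9, C9=C10, C7=C8) | [Li]OC1=C[C@H](C(C)=C)CC=C1C | intermediate
4 | (5R,6S)-6-methylcarvone (methyl trans to isopropenyl; 6-epimer carried along) | O=C1C(C)=CC[C@@H](C(C)=C)[C@@H]1C | intermediate
5 | 3-bromo-2-(phenylsulfonyl)prop-1-ene | C=C(CBr)S(=O)(=O)c1ccccc1 | starting material
6 | lithium enolate of 4 (tetrasubstituted C9=C10) | [Li]OC1=C(C)[C@H](C(C)=C)CC=C1C | intermediate
7 | (5S,6S)-6-methyl-6-[2-(phenylsulfonyl)allyl]carvone (methyl cis, sulfonylallyl trans to isopropenyl) | O=C1C(C)=CC[C@@H](C(C)=C)[C@]1(C)CC(=C)S(=O)(=O)c1ccccc1 | intermediate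
8 | trans-decalin enone: C9 ketone, C7=C8 with 8-methyl, 4,4-dimethyl, 10β-methyl, 5α-H, equatorial 2α-SO2Ph | O=C1C(C)=CC[C@H]2C(C)(C)C[C@H](S(=O)(=O)c3ccccc3)C[C@@]21C | intermediate
9 | allylmagnesium bromide | C=CC[Mg]Br | starting material
10 | 9α-allyl-9β-hydroxy derivative of 8 (C7=C8 retained, 2α-SO2Ph) | C=CC[C@]1(O)C(C)=CC[C@H]2C(C)(C)C[C@H](S(=O)(=O)c3ccccc3)C[C@@]21C | intermediate
11 | 9-allyl-8-methyl-8-en-7-one, 2α-SO2Ph, 5α-H, 10β-methyl | C=CCC1=C(C)C(=O)C[C@H]2C(C)(C)C[C@H](S(=O)(=O)c3ccccc3)C[C@@]21C | intermediate
12 | lithium C7 enolate (C7=C8), 9β-allyl, 9α-H, sulfone removed | C=CC[C@H]1C(C)=C(O[Li])C[C@H]2C(C)(C)CCC[C@@]21C | intermediate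
13 | 7-trimethylsilyloxy-14,15,16-trinorlabda-7,12-diene (9α-H) | C=CC[C@H]1C(C)=C(O[Si](C)(C)C)C[C@H]2C(C)(C)CCC[C@@]21C | intermediate
14 | 8α-trimethylsilyloxy-14,15,16-trinorlabd-12-en-7-one | C=CC[C@H]1[C@](C)(O[Si](C)(C)C)C(=O)C[C@H]2C(C)(C)CCC[C@@]21C | intermediate
15 | 8α-hydroxy-14,15,16-trinorlabd-12-en-7-one (8β-methyl) | C=CC[C@H]1[C@](C)(O)C(=O)C[C@H]2C(C)(C)CCC[C@@]21C | intermediate
16 | 7,8α-bis(triethylsilyloxy)-14,15,16-trinorlabda-6,12-diene | C=CC[C@H]1[C@](C)(O[Si](CC)(CC)CC)C(O[Si](CC)(CC)CC)=C[C@H]2C(C)(C)CCC[C@@]21C | intermediate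
17 | 6α,8α-bis(triethylsilyloxy)-14,15,16-trinorlabd-12-en-7-one | C=CC[C@H]1[C@](C)(O[Si](CC)(CC)CC)C(=O)[C@H](O[Si](CC)(CC)CC)[C@H]2C(C)(C)CCC[C@@]21C | intermediate
18 | 6α,8α-bis(triethylsilyloxy)-14,15,16-trinorlabd-12-en-7β-ol | C=CC[C@H]1[C@](C)(O[Si](CC)(CC)CC)[C@@H](O)[C@H](O[Si](CC)(CC)CC)[C@H]2C(C)(C)CCC[C@@]21C | intermediate
19 | acetic anhydride | CC(=O)OC(C)=O | starting material
20 | 7β-acetoxy-6α,8α-bis(triethylsilyloxy)-14,15,16-trinorlabd-12-ene | C=CC[C@H]1[C@](C)(O[Si](CC)(CC)CC)[C@@H](OC(C)=O)[C@H](O[Si](CC)(CC)CC)[C@H]2C(C)(C)CCC[C@@]21C | intermediate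
21 | methacrolein | C=C(C)C=O | starting material
22 | (12E)-7β-acetoxy-6α,8α-bis(triethylsilyloxy)-15-norlabd-12-en-14-al | O=C/C(C)=C/C[C@H]1[C@](C)(O[Si](CC)(CC)CC)[C@@H](OC(C)=O)[C@H](O[Si](CC)(CC)CC)[C@H]2C(C)(C)CCC[C@@]21C | intermediate
23 | methyltriphenylphosphonium bromide | C[P+](c1ccccc1)(c1ccccc1)c1ccccc1.[Br-] | starting material
24 | methylenetriphenylphosphorane | C=P(c1ccccc1)(c1ccccc1)c1ccccc1 | intermediate
25 | (12E)-7β-acetoxy-6α,8α-bis(triethylsilyloxy)labda-12,14-diene | C=C/C(C)=C/C[C@H]1[C@](C)(O[Si](CC)(CC)CC)[C@@H](OC(C)=O)[C@H](O[Si](CC)(CC)CC)[C@H]2C(C)(C)CCC[C@@]21C | intermediate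
26 | (12E)-7β-acetoxylabda-12,14-diene-6α,8α-diol | C=C/C(C)=C/C[C@H]1[C@](C)(O)[C@@H](OC(C)=O)[C@H](O)[C@H]2C(C)(C)CCC[C@@]21C | intermediate
27 | (12E)-7β-acetoxy-8α-hydroxylabda-12,14-dien-6-one | C=C/C(C)=C/C[C@H]1[C@](C)(O)[C@@H](OC(C)=O)C(=O)[C@H]2C(C)(C)CCC[C@@]21C | intermediate
28 | (12E)-7β-acetoxylabda-12,14-diene-6β,8α-diol (CNP0225877.1) | C=C/C(C)=C/C[C@H]1[C@](C)(O)[C@@H](OC(C)=O)[C@@H](O)[C@H]2C(C)(C)CCC[C@@]21C | target

Total step count: 16. Longest linear sequence: 16 steps (1 → 28).

Steps most likely to fail

**Step 3.** The C4 radical may pick up a second hydrogen atom before it cyclises. Hydrogen-atom transfer may also go to the vinyl sulfone or the enone instead of the isopropenyl group. The fallback sets out from 7. Ionic Markovnikov addition of HBr (HBr/AcOH, 0 °C), the classical hydrobromination of the carvone side chain, should give the tertiary bromide F1. Slow addition of Bu3SnH/AIBN in toluene at 80 °C then generates the same C4 radical by bromine abstraction, which does not depend on any choice between alkenes. The tin-hydride Giese cyclisation rejoins the route at 8.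

**Step 6.** Amide or alkoxide base may move the allyl double bond into conjugation before electron transfer. The C–S cleavage may stay incomplete, or proton exchange may scramble the enolate before silylation. The fallback sets out from 10, which holds no enone. The sulfone is removed there on its own with Na(Hg)/Na2HPO4 in MeOH, which should give the sulfone-free allylic alcohol F2. Pyridinium chlorochromate converts this into the sulfone-free enone F3. The Li/NH3–Me3SiCl sequence then has a single task and needs half the metal and base, and it rejoins the route at 13.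

**Step 16.** The acetyl group may migrate from O7 to the new cis 6β-alkoxide, or the β-hydroxy ketone may undergo base-induced retro-aldol cleavage. The fallback sets out from 27. LiAlH4 in Et2O reduces the ketone from the same α face and removes the acetate at once, giving the 6β,7β,8α-triol F4. Ac2O/pyridine at 0 °C should then acetylate only the equatorial secondary 7β-hydroxyl. The 6β-hydroxyl is axial under two syn-axial methyls and the 8α-hydroxyl is tertiary. This selectivity is known for 6β,7β-dihydroxylabdanes of the forskolin type. The sequence arrives at 28.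

Further compounds
F1 | step 3 | (5R,6S)-5-(2-bromopropan-2-yl)-2,6-dimethyl-6-[2-(phenylsulfonyl)allyl]cyclohex-2-en-1-one | O=C1C(C)=CC[C@@H](C(C)(C)Br)[C@]1(C)CC(=C)S(=O)(=O)c1ccccc1
F2 | step 6 | 9α-allyl-9β-hydroxy-4,4,8,10β-tetramethyl-trans-decal-7-ene (sulfone-free analogue of 10) | C=CC[C@]1(O)C(C)=CC[C@H]2C(C)(C)CCC[C@@]21C
F3 | step 6 | 14,15,16-trinorlabda-8,12-dien-7-one (sulfone-free analogue of 11) | C=CCC1=C(C)C(=O)C[C@H]2C(C)(C)CCC[C@@]21C
F4 | step 16 | (12E)-labda-12,14-diene-6β,7β,8α-triol | C=C/C(C)=C/C[C@H]1[C@](C)(O)[C@@H](O)[C@@H](O)[C@H]2C(C)(C)CCC[C@@]21C
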